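The chromone is cut across its pyranone ring at C8a–O1, C4a–C4 and O1–C2, so that ring A arrives as an aryne and C2–C4 with the aryloxy group as a 3-aryloxypropiolic acid. The step exploits the fact that C4a and C8a are adjacent ring A carbons and that the C5 methoxy group next to C4a polarises a C4a–C8a aryne. Carboxylate oxygen adds at C8a, the acyl group moves to C4a, and the phenoxide closes onto C2, giving the pyranone in one operation. The precursor is a fully substituted 2-silylaryl triflate already carrying both methoxy groups and the C8 prenyl group, made by two directed lithiations.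

Key step: step 9

Remark: chromone numbering (O1, C2 to C4, C4a, C5 to C8, C8a) is used for all intermediates; in silyl triflate 10 silicon sits on the future C4a and the triflate on the future C8a.
Remark: the 4′-hydroxyl is carried as its methoxymethyl (MOM) ether, and silicon is introduced before the prenyl group so that no lithiation is run in the presence of the benzylic–allylic CH2 of the prenyl group.

Step 1
Reactants: 1 3,5-dimethoxyphenol
Product: 2 3,5-dimethoxyphenyl N,N-diethylcarbamate
Conditions: NaH, THF, 0 °C; Et2NCOCl, 0 °C → reflux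
Reagents that add atoms: N,N-diethylcarbamoyl chloride, CCN(CC)C(Cl)=O
Why: O-acylation of the sodium phenoxide installs the diethylcarbamate, the strongest oxygen-based director for ortho-lithiation and inert to alkyllithiums at −78 °C.

Step 2
Reactants: 2 3,5-dimethoxyphenyl N,N-diethylcarbamate
Product: 4 3,5-dimethoxy-2-(trimethylsilyl)phenyl N,N-diethylcarbamate, via C2 aryllithium 3 (not isolated)
Conditions: s-BuLi, TMEDA, THF, −78 °C; TMSCl, −78 °C → rt
Reagents that add atoms: chlorotrimethylsilane, C[Si](C)(C)Cl
Why: Directed ortho-metalation should remove the proton at C2, which is flanked and acidified by the carbamate and one methoxy group, in preference to C4 between the two weaker methoxy directors, and the aryllithium is silylated by TMSCl.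

Step 3
Reactants: 4 3,5-dimethoxy-2-(trimethylsilyl)phenyl N,N-diethylcarbamate; 5 prenyl bromide
Product: 8 3,5-dimethoxy-2-(3-methylbut-2-en-1-yl)-6-(trimethylsilyl)phenyl N,N-diethylcarbamate, via C6 aryllithium 6 (not isolated), via arylcopper 7 (not isolated)
Conditions: s-BuLi, TMEDA, THF, −78 °C; CuBr·SMe2, −78 → −40 °C; prenyl bromide, −40 → 0 °C
Reagents that add atoms: none
Why: A second directed ortho-metalation at the remaining carbamate/methoxy-flanked position (silicon blocks the other), transmetalation to the arylcopper and SN2 allylation with prenyl bromide should give the linear prenyl arene, the low temperature and the copper stage suppressing the anionic ortho-Fries shift and SN2′ coupling.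

Step 4
Reactants: 8 3,5-dimethoxy-2-(3-methylbut-2-en-1-yl)-6-(trimethylsilyl)phenyl N,N-diethylcarbamate
Product: 9 3,5-dimethoxy-2-(3-methylbut-2-en-1-yl)-6-(trimethylsilyl)phenol
Conditions: LiAlH4, THF, reflux; aq. potassium sodium tartrate (KNaC4H4O6) work-up
Reagents that add atoms: none
Why: Hydride reduction of the hindered aryl carbamate releases the phenoxide (the carbamoyl carbon leaves as N,N-diethylmethylamine) without touching the arylsilane, the aryl ethers or the trisubstituted alkene, and the near-neutral tartrate work-up avoids acid-promoted ipso-protodesilylation of the electron-rich arylsilane.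

Step 5
Reactants: 9 3,5-dimethoxy-2-(3-methylbut-2-en-1-yl)-6-(trimethylsilyl)phenol
Product: 10 3,5-dimethoxy-2-(3-methylbut-2-en-1-yl)-6-(trimethylsilyl)phenyl trifluoromethanesulfonate
Conditions: n-BuLi, Et2O, −78 °C; Tf2O, −78 → 0 °C
Reagents that add atoms: trifluoromethanesulfonic anhydride, O=S(=O)(OS(=O)(=O)C(F)(F)F)C(F)(F)F
Why: O-sulfonylation of the lithium phenoxide with triflic anhydride at low temperature, the usual last step towards ortho-silylaryl triflates, runs under non-acidic conditions that spare the arylsilane and the alkene.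

Step 6
Reactants: 11 hydroquinone
Product: 12 4-(methoxymethoxy)phenol
Conditions: hydroquinone (3 equiv), NaH (1 equiv), DMF, 0 °C; MOMCl (1 equiv), 0 °C → rt, under argon
Reagents that add atoms: chloromethyl methyl ether, COCCl
Why: Williamson-type O-alkylation of the monosodium phenoxide, with excess hydroquinone biasing towards the mono-ether and the water-soluble diol removed by aqueous washing.

Step 7
Reactants: 12 4-(methoxymethoxy)phenol; 13 trichloroethylene
Product: 14 1-{[(E)-1,2-dichloroethenyl]oxy}-4-(methoxymethoxy)benzene
Conditions: K2CO3, DMF, 70 °C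
Reagents that add atoms: none
Why: Base converts trichloroethylene into dichloroacetylene in situ and the phenoxide adds to it in anti fashion, the established route to aryl (E)-1,2-dichlorovinyl ethers, whose alkene geometry is erased in the next step.

Step 8
Reactants: 14 1-{[(E)-1,2-dichloroethenyl]oxy}-4-(methoxymethoxy)benzene
Product: 17 3-[4-(methoxymethoxy)phenoxy]prop-2-ynoic acid, via chloroalkynyl ether 15 (not isolated), via lithium acetylide 16 (not isolated)
Conditions: n-BuLi (2.2 equiv), THF, −78 → −40 °C; CO2, −78 → 0 °C; cold 1 M HCl to pH 3, immediate extraction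
Reagents that add atoms: carbon dioxide, O=C=O
Why: The first equivalent of n-BuLi dehydrochlorinates to the chloroalkynyl ether and the second performs chlorine–lithium exchange to the lithium aryloxyacetylide, which is carboxylated by CO2 (acetylide carboxylation), while the MOM ether is not lithiated at −78 °C and brief cold acidification leaves the acetal and the push–pull alkyne intact.

Step 9
Reactants: 10 3,5-dimethoxy-2-(3-methylbut-2-en-1-yl)-6-(trimethylsilyl)phenyl trifluoromethanesulfonate; 17 3-[4-(methoxymethoxy)phenoxy]prop-2-ynoic acid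
Product: 20 5,7-dimethoxy-2-[4-(methoxymethoxy)phenoxy]-8-(3-methylbut-2-en-1-yl)-4H-chromen-4-one, via aryne 18 (not isolated), via ortho-hydroxyaryl ynone 19 (not isolated)
Conditions: CsF (4 equiv), THF, 17 stirred with CsF at rt, then 10, sealed tube, 90 °C
Reagents that add atoms: none
Why: Fluoride attacks silicon and triflate leaves to give aryne 18, whose C8a terminus is the more electrophilic one because the inductively withdrawing C5 methoxy group stabilises developing negative charge at C4a, so the caesium carboxylate of 17 should bond through oxygen at C8a. The C4a anion then adds to the neighbouring ester carbonyl and the four-membered adduct opens to the C8a phenoxide and the C4a ynone 19, a net carbon–oxygen insertion of the kind known for fluoride-generated arynes and carboxylic acids, which with arylpropiolic acids gives flavones. The phenoxide adds to the aryloxy-bearing alkyne carbon in a 6-endo-dig oxa-Michael closure of the pyranone, and the acid proton ends at C3. No stereocentre is formed. The one selectivity needed is the regiochemistry of addition to the unsymmetrical aryne, secured by the C5 methoxy group, whose electronic bias should outweigh the steric shielding of C8a by the C8 methylene; the silicon-between-oxygens arrangement of 10 is that of the usual 3-methoxybenzyne precursors.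

Step 10
Reactants: 20 5,7-dimethoxy-2-[4-(methoxymethoxy)phenoxy]-8-(3-methylbut-2-en-1-yl)-4H-chromen-4-one
Product: 21 7-O-methylepimedonin G, 5-hydroxy-2-(4-hydroxyphenoxy)-7-methoxy-8-(3-methylbut-2-en-1-yl)-4H-chromen-4-one
Conditions: BCl3 (4 equiv), CH2Cl2, −78 → 0 °C; ice-water
Reagents that add atoms: none
Why: BCl3 binds the C4 carbonyl and the peri C5 methoxy oxygen in a six-membered chelate, so only that ether is demethylated while the unchelated C7 methoxy group survives, and the same Lewis acid cleaves the MOM acetal at low temperature (chelation-controlled ether cleavage plus Lewis acid acetal cleavage); the prenyl group has no free ortho hydroxyl to cyclise onto it and the aprotic medium spares the C2 aryloxy group.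

Compound list
1 | 3,5-dimethoxyphenol | COc1cc(O)cc(OC)c1 | starting material
2 | 3,5-dimethoxyphenyl N,N-diethylcarbamate | CCN(CC)C(=O)Oc1cc(OC)cc(OC)c1 | intermediate
3 | [2-(diethylcarbamoyloxy)-4,6-dimethoxyphenyl]lithium | CCN(CC)C(=O)Oc1cc(OC)cc(OC)c1[Li] | intermediate (not isolated)
4 | 3,5-dimethoxy-2-(trimethylsilyl)phenyl N,N-diethylcarbamate | CCN(CC)C(=O)Oc1cc(OC)cc(OC)c1[Si](C)(C)C | intermediate
5 | prenyl bromide (1-bromo-3-methylbut-2-ene) | CC(C)=CCBr | starting material
6 | [2-(diethylcarbamoyloxy)-4,6-dimethoxy-3-(trimethylsilyl)phenyl]lithium | CCN(CC)C(=O)Oc1c([Li])c(OC)cc(OC)c1[Si](C)(C)C | intermediate (not isolated)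
7 | [2-(diethylcarbamoyloxy)-4,6-dimethoxy-3-(trimethylsilyl)phenyl]copper | CCN(CC)C(=O)Oc1c([Cu])c(OC)cc(OC)c1[Si](C)(C)C | intermediate (not isolated)
8 | 3,5-dimethoxy-2-(3-methylbut-2-en-1-yl)-6-(trimethylsilyl)phenyl N,N-diethylcarbamate | CCN(CC)C(=O)Oc1c(CC=C(C)C)c(OC)cc(OC)c1[Si](C)(C)C | intermediate
9 | 3,5-dimethoxy-2-(3-methylbut-2-en-1-yl)-6-(trimethylsilyl)phenol | COc1cc(OC)c([Si](C)(C)C)c(O)c1CC=C(C)C | intermediate
10 | 3,5-dimethoxy-2-(3-methylbut-2-en-1-yl)-6-(trimethylsilyl)phenyl trifluoromethanesulfonate | COc1cc(OC)c([Si](C)(C)C)c(OS(=O)(=O)C(F)(F)F)c1CC=C(C)C | intermediate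
11 | hydroquinone | Oc1ccc(O)cc1 | starting material
12 | 4-(methoxymethoxy)phenol | COCOc1ccc(O)cc1 | intermediate
13 | trichloroethylene | ClC=C(Cl)Cl | starting material
14 | 1-{[(E)-1,2-dichloroethenyl]oxy}-4-(methoxymethoxy)benzene | COCOc1ccc(O/C(Cl)=C\Cl)cc1 | intermediate
15 | 1-[(chloroethynyl)oxy]-4-(methoxymethoxy)benzene | COCOc1ccc(OC#CCl)cc1 | intermediate (not isolated)
16 | {[4-(methoxymethoxy)phenoxy]ethynyl}lithium | COCOc1ccc(OC#C[Li])cc1 | intermediate (not isolated)
17 | 3-[4-(methoxymethoxy)phenoxy]prop-2-ynoic acid | OC(=O)C#COc1ccc(OCOC)cc1 | intermediate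
18 | 3,5-dimethoxy-6-(3-methylbut-2-en-1-yl)benzyne (1,2-didehydrobenzene) | COC1=CC(OC)=C(CC=C(C)C)C#C1 | intermediate (not isolated)
19 | 1-[2-hydroxy-4,6-dimethoxy-3-(3-methylbut-2-en-1-yl)phenyl]-3-[4-(methoxymethoxy)phenoxy]prop-2-yn-1-one | COCOc1ccc(OC#CC(=O)c2c(OC)cc(OC)c(CC=C(C)C)c2O)cc1 | intermediate (not isolated)
20 | 5,7-dimethoxy-2-[4-(methoxymethoxy)phenoxy]-8-(3-methylbut-2-en-1-yl)-4H-chromen-4-one | COCOc1ccc(Oc2cc(=O)c3c(OC)cc(OC)c(CC=C(C)C)c3o2)cc1 | intermediate
21 | 7-O-methylepimedonin G, 5-hydroxy-2-(4-hydroxyphenoxy)-7-methoxy-8-(3-methylbut-2-en-1-yl)-4H-chromen-4-one | COc1cc(O)c2c(=O)cc(Oc3ccc(O)cc3)oc2c1CC=C(C)C | target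

Total step count: 10
Longest linear sequence: 7 (steps 1 to 5, then 9 and 10)

Steps most likely to fail

1. Step 9. The C4a aryl anion may be protonated by the bifluoride formed from the acid before it reaches the vinylogous-carbonate carbonyl, which would give only O-arylation. The push–pull alkynoate may also be lost by decarboxylation at the temperature needed, or the aryl anion may add to the alkyne carbon instead of the carbonyl. The fallback sets out from triflate 10 and rejoins at chromone 20, using the robust parent case of the insertion and building the C2–O bond by addition–elimination. CsF and acetic acid in THF should give 1-[2-hydroxy-4,6-dimethoxy-3-(3-methylbut-2-en-1-yl)phenyl]ethan-1-one F1. KOt-Bu and CS2 in THF condense this to 4-hydroxy-5,7-dimethoxy-8-(3-methylbut-2-en-1-yl)-2H-chromene-2-thione F2. MeI and K2CO3 in acetone give 5,7-dimethoxy-8-(3-methylbut-2-en-1-yl)-2-(methylsulfanyl)-4H-chromen-4-one F3. H2O2 in hexafluoroisopropanol, which oxidises sulfides in preference to alkenes, gives 2-(methanesulfinyl)-5,7-dimethoxy-8-(3-methylbut-2-en-1-yl)-4H-chromen-4-one F4. Displacement of the sulfinyl group at C2 by phenol 12 (K2CO3, DMF, rt) then gives chromone 20.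

2. Step 8. The free ynol-ether acid may hydrate or decarboxylate during acidification and isolation. The fallback sets out from lithium acetylide 16 and rejoins at chromone 20 without ever handling the free acid. The acetylide is quenched with 2-(trimethylsilyl)ethyl chloroformate instead of CO2 to give the neutral, chromatographable ester 2-(trimethylsilyl)ethyl 3-[4-(methoxymethoxy)phenoxy]prop-2-ynoate F5. In the fluoride step CsF unmasks the carboxylate of 17 by β-elimination of the silylethyl group in the same flask in which it releases aryne 18, with one equivalent of tert-butanol as proton source for C3.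

3. Step 10. HCl formed in the medium may add across the prenyl alkene, the liberated chloromethyl ether may alkylate the electron-rich rings, or chloride may displace the aryloxy group at the boron-activated C2. The fallback sets out from chromone 20 and rejoins at target 21 in two milder stages. MgI2·OEt2 in toluene–Et2O at 60 °C demethylates only the chelated C5 ether through the magnesium chelate, without protic acid or boron halide, to give 5-hydroxy-7-methoxy-2-[4-(methoxymethoxy)phenoxy]-8-(3-methylbut-2-en-1-yl)-4H-chromen-4-one F6. The MOM group is then removed with NaHSO4 on silica in CH2Cl2 at room temperature, a heterogeneous acid without nucleophilic solvent.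

Further compounds
F1 | step 9 | 1-[2-hydroxy-4,6-dimethoxy-3-(3-methylbut-2-en-1-yl)phenyl]ethan-1-one | CC(=O)c1c(OC)cc(OC)c(CC=C(C)C)c1O
F2 | step 9 | 4-hydroxy-5,7-dimethoxy-8-(3-methylbut-2-en-1-yl)-2H-chromene-2-thione | COc1cc(OC)c2C(O)=CC(=S)Oc2c1CC=C(C)C
F3 | step 9 | 5,7-dimethoxy-8-(3-methylbut-2-en-1-yl)-2-(methylsulfanyl)-4H-chromen-4-one | COc1cc(OC)c2c(=O)cc(SC)oc2c1CC=C(C)C
F4 | step 9 | 2-(methanesulfinyl)-5,7-dimethoxy-8-(3-methylbut-2-en-1-yl)-4H-chromen-4-one (racemic at sulfur) | COc1cc(OC)c2c(=O)cc(S(C)=O)oc2c1CC=C(C)C
F5 | step 8 | 2-(trimethylsilyl)ethyl 3-[4-(methoxymethoxy)phenoxy]prop-2-ynoate | COCOc1ccc(OC#CC(=O)OCC[Si](C)(C)C)cc1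
F6 | step 10 | 5-hydroxy-7-methoxy-2-[4-(methoxymethoxy)phenoxy]-8-(3-methylbut-2-en-1-yl)-4H-chromen-4-one | COCOc1ccc(Oc2cc(=O)c3c(O)cc(OC)c(CC=C(C)C)c3o2)cc1
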